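A direct plan would build the chain around the C2–C3 bond: a sparteine-lithiated, silyl-protected O-(2-arylethyl) diisopropylcarbamate A2 would open the silyl-protected, enantioenriched β-lactone A1 to the α-carbamoyloxy β′-hydroxy ketone A3.
A borinate-directed hydride reduction of A3, then cleavage of the carbamate with LiAlH4 and of the two aryl silyl ethers, would finish it.
Its weakest point would be (a) the carbanion–lactone union itself: an α-oxy organolithium has not been acylated by a β-lactone, the lactone could be enolised or the new ketone could add a second carbanion, and C2 would end up between C=O and the carbamate oxygen in A3, where the lithium alkoxide formed in the same flask could epimerise it.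
Next would be (b) the cleavage of the hindered diisopropylcarbamate with LiAlH4 at reflux followed by aqueous base, the step least welcome on the fully assembled polyol.
Last would be (c) the overhead: two silylations, a carbamoylation and the carbamate removal would be four of eight steps that form no skeletal bond and set no stereocentre, and C5 would need a bespoke chiral aluminium catalyst.

The new plan would cut the two aryl O-benzyl bonds last, read C5–OH as a ketone and O3–C3–C4–C5=O as a 4,5-dihydro-1,2-oxazole template, and cut that ring across C4–C5 and O–C3 (not C2–C3).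
This gives a nitrile oxide (C5–C7 with the guaiacyl ring) and the allylic alcohol (S)-ArCH2–CH(OH)–CH=CH2 (C1–C4), itself made from (S)-epichlorohydrin by forming C1–C(aryl) and C3=C4.
The feature that allows it: O3 and O5 stand 1,3 across the C4 methylene, and the C2 hydroxyl sits directly beside C3, so its magnesium alkoxide can hold the nitrile oxide and deliver its oxygen to one face of C3=C4.
The two benzene rings are bought; the only ring formed is the five-membered heterocycle, which is opened again by N–O hydrogenolysis, after which the freed C3–OH directs hydride to C5.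
No carbanion meets a lactone, no stereocentre ever lies α to a carbonyl, no carbamate or silyl group has to be removed, and the last step is a neutral hydrogenolysis over Pd/C.

Key step: step 6

Remark: chain atoms are numbered as in the target, from C1 (the CH2 on the 4-hydroxyphenyl ring) to C7 (the CH2 on the guaiacyl ring); oxime 10 is taken as its E/Z mixture, since both isomers give the same hydroximoyl chloride.

Step 1
Reactants: 1 1-(benzyloxy)-4-bromobenzene; 2 (S)-2-(chloromethyl)oxirane [(S)-epichlorohydrin]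
Product: 4 (S)-1-[4-(benzyloxy)phenyl]-3-chloropropan-2-ol, via arylmagnesium bromide 3 (not isolated)
Conditions: Mg (1.1 equiv), THF, reflux; CuI (copper monoiodide, 10 mol %), then 2 (0.9 equiv), THF, −40 → 0 °C; aq. NH4Cl
Reagents that add atoms: none
Why: Copper-catalysed Grignard opening of a terminal epoxide by SN2 attack at the unsubstituted ring carbon, which at −40 °C should be faster than displacement of the primary chloride; the stereocentre of 2 is not touched, so the bought (S)-configuration becomes C2 of the target.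

Step 2
Reactants: 4 (S)-1-[4-(benzyloxy)phenyl]-3-chloropropan-2-ol
Product: 6 (S)-1-[4-(benzyloxy)phenyl]but-3-en-2-ol, via epoxide 5 (not isolated)
Conditions: Me3S+ I− (4.0 equiv), n-BuLi (3.9 equiv), THF, −20 °C; add 4, −20 °C → rt; H2O
Reagents that add atoms: trimethylsulfonium iodide, C[S+](C)C.[I-]
Why: One-carbon homologation of a terminal epoxide to an allylic alcohol with excess dimethylsulfonium methylide (the Corey–Chaykovsky ylide), which should first close the chlorohydrin to epoxide 5 by internal SN2 at CH2Cl, then open 5 at its CH2, the sulfonium betaine losing Me2S by α′,β-elimination; C2 is a spectator throughout and stays (S).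

Step 3
Reactants: 7 4-(3-hydroxypropyl)-2-methoxyphenol (dihydroconiferyl alcohol)
Product: 8 3-[4-(benzyloxy)-3-methoxyphenyl]propan-1-ol
Conditions: BnBr (1.05 equiv), K2CO3 (1.5 equiv), acetone, reflux
Reagents that add atoms: benzyl bromide, BrCc1ccccc1
Why: Williamson ether synthesis in which carbonate deprotonates only the phenol, so the primary alcohol stays free; the benzyl ether shields the guaiacol from the hypochlorite and the magnesium bases of step 6.

Step 4
Reactants: 8 3-[4-(benzyloxy)-3-methoxyphenyl]propan-1-ol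
Product: 9 3-[4-(benzyloxy)-3-methoxyphenyl]propanal
Conditions: TEMPO (10 mol %), PhI(OAc)2 (1.1 equiv), CH2Cl2, rt
Reagents that add atoms: none
Why: Oxoammonium-mediated (TEMPO) oxidation of a primary alcohol should stop at the aldehyde and uses no chlorinating co-oxidant that could attack the electron-rich ring.

Step 5
Reactants: 9 3-[4-(benzyloxy)-3-methoxyphenyl]propanal
Product: 10 3-[4-(benzyloxy)-3-methoxyphenyl]propanal oxime (E/Z mixture)
Conditions: NH2OH·HCl (1.2 equiv), NaOAc (1.5 equiv), EtOH/H2O, rt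
Reagents that add atoms: hydroxylamine hydrochloride, Cl.NO
Why: Condensation of the aldehyde with hydroxylamine should give the aldoxime cleanly; no stereocentre is involved and the oxime geometry is immaterial for the next step.

Step 6
Reactants: 10 3-[4-(benzyloxy)-3-methoxyphenyl]propanal oxime; 6 (S)-1-[4-(benzyloxy)phenyl]but-3-en-2-ol
Product: 14 (1S)-2-[4-(benzyloxy)phenyl]-1-[(5S)-3-{2-[4-(benzyloxy)-3-methoxyphenyl]ethyl}-4,5-dihydro-1,2-oxazol-5-yl]ethan-1-ol, via hydroximoyl chloride 11 (not isolated), via bromomagnesium alkoxide 12 (not isolated), via nitrile oxide 13 (not isolated)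
Conditions: 10 (1.3 equiv), t-BuOCl (1.3 equiv), CH2Cl2, −78 °C; separately 6 (1.0 equiv), i-PrOH (3.3 equiv), EtMgBr (3.0 equiv, 3 M in Et2O), CH2Cl2, 0 °C; add the solution of 11 slowly, 0 °C → rt; aq. NH4Cl
Reagents that add atoms: none
Why: t-BuOCl converts aldoxime 10 into hydroximoyl chloride 11, which on slow addition to the bromomagnesium alkoxides loses HCl to give nitrile oxide 13 at a magnesium centre that also carries the allylic alkoxide 12, and a concerted 1,3-dipolar cycloaddition then forms C4–C5 and O–C3 in one event. The closest known reaction type is the magnesium-alkoxide-directed nitrile oxide cycloaddition to chiral secondary allylic alcohols, used as a hydroxyl-directed aldol surrogate. The five-membered 4,5-dihydro-1,2-oxazole closes by intermolecular [3+2] cycloaddition, suprafacial on the alkene, with oxygen going to the internal carbon C3 as is normal for a monosubstituted alkene and as the O–Mg–O bridge demands. The new centre C3 (ring C5) is set by C2: in the bridged transition state the C2–O–Mg bond lies outside, H inside and the CH2Ar group anti to the incoming dipole, which should lead to the 2,3-syn (threo) adduct, (5S) from (S)-6. The step needs face selectivity and must outrun furoxan formation and the unselective unbridged pathway; the free C2 hydroxyl as its magnesium salt, CH2Cl2 as a non-coordinating solvent and the slow feed of 11 secure this, and the hypochlorite is consumed at −78 °C before it meets the alkene. Two simple pieces, one with a single bought stereocentre and one achiral, would thus give a product that holds the full C1–C7 chain, both aryl groups, two of the three stereocentres and the C5 carbonyl in masked form.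

Step 7
Reactants: 14 (1S)-2-[4-(benzyloxy)phenyl]-1-[(5S)-3-{2-[4-(benzyloxy)-3-methoxyphenyl]ethyl}-4,5-dihydro-1,2-oxazol-5-yl]ethan-1-ol
Product: 16 (5S,6S)-1-[4-(benzyloxy)-3-methoxyphenyl]-7-[4-(benzyloxy)phenyl]-5,6-dihydroxyheptan-3-one, via β-hydroxy imine 15 (not isolated)
Conditions: Raney Ni, H2 (1 atm), B(OH)3 (3 equiv), MeOH/H2O 5:1, rt
Reagents that add atoms: water, O
Why: Hydrogenolysis of the isoxazoline N–O bond on Raney Ni gives the β-hydroxy imine 15, which the boric acid buffer should hydrolyse to the ketone before it can be reduced to the amine; C2 and C3 are not α to the new carbonyl and cannot epimerise, and aryl benzyl ethers should survive Raney Ni at 1 atm H2 and room temperature.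

Step 8
Reactants: 16 (5S,6S)-1-[4-(benzyloxy)-3-methoxyphenyl]-7-[4-(benzyloxy)phenyl]-5,6-dihydroxyheptan-3-one
Product: 18 (2S,3S,5S)-1-[4-(benzyloxy)phenyl]-7-[4-(benzyloxy)-3-methoxyphenyl]heptane-2,3,5-triol, via bis(diethylborinate) chelate 17 (not isolated)
Conditions: Et2BOMe (2.2 equiv), THF/MeOH 4:1, −78 °C; NaBH4 (1.5 equiv), −78 °C; AcOH; MeOH co-evaporation
Reagents that add atoms: none
Why: Narasaka–Prasad reduction, in which the diethylborinate on O3 binds the C5 carbonyl in a six-membered half-chair and external hydride adds axially to give the 3,5-syn diol, that is (5S); two equivalents of Et2BOMe cap both hydroxyls so that the C2 oxygen should not compete as a ligand for the boron on O3.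

Step 9
Reactants: 18 (2S,3S,5S)-1-[4-(benzyloxy)phenyl]-7-[4-(benzyloxy)-3-methoxyphenyl]heptane-2,3,5-triol
Product: 19 (2S,3S,5S)-1-(4-hydroxyphenyl)-7-(4-hydroxy-3-methoxyphenyl)heptane-2,3,5-triol
Conditions: H2 (1 atm), Pd/C (10 % Pd), EtOAc/MeOH, rt
Reagents that add atoms: none
Why: Hydrogenolysis of the two aryl benzyl ethers over Pd/C under neutral conditions; none of the three carbinol carbons is benzylic, so no C–O bond at a stereocentre is broken and (2S,3S,5S) is retained.

**Compound list**
1 | 1-(benzyloxy)-4-bromobenzene | Brc1ccc(OCc2ccccc2)cc1 | starting material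
2 | (S)-2-(chloromethyl)oxirane, (S)-epichlorohydrin | ClC[C@@H]1CO1 | starting material
3 | [4-(benzyloxy)phenyl]magnesium bromide (formed in the flask) | Br[Mg]c1ccc(OCc2ccccc2)cc1 | intermediate
4 | (S)-1-[4-(benzyloxy)phenyl]-3-chloropropan-2-ol | ClC[C@@H](O)Cc1ccc(OCc2ccccc2)cc1 | intermediate
5 | (S)-2-[4-(benzyloxy)benzyl]oxirane (formed in the flask) | C1[C@@H](O1)Cc2ccc(OCc3ccccc3)cc2 | intermediate
6 | (S)-1-[4-(benzyloxy)phenyl]but-3-en-2-ol | C=C[C@@H](O)Cc1ccc(OCc2ccccc2)cc1 | intermediate
7 | 4-(3-hydroxypropyl)-2-methoxyphenol (dihydroconiferyl alcohol) | COc1cc(CCCO)ccc1O | starting material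
8 | 3-[4-(benzyloxy)-3-methoxyphenyl]propan-1-ol | COc1cc(CCCO)ccc1OCc1ccccc1 | intermediate
9 | 3-[4-(benzyloxy)-3-methoxyphenyl]propanal | COc1cc(CCC=O)ccc1OCc1ccccc1 | intermediate
10 | 3-[4-(benzyloxy)-3-methoxyphenyl]propanal oxime (E/Z mixture) | COc1cc(CCC=NO)ccc1OCc1ccccc1 | intermediate
11 | 3-[4-(benzyloxy)-3-methoxyphenyl]-N-hydroxypropanimidoyl chloride (formed in the flask) | COc1cc(CCC(Cl)=NO)ccc1OCc1ccccc1 | intermediate
12 | bromomagnesium (S)-1-[4-(benzyloxy)phenyl]but-3-en-2-olate (formed in the flask) | C=C[C@@H](O[Mg]Br)Cc1ccc(OCc2ccccc2)cc1 | intermediate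
13 | 3-[4-(benzyloxy)-3-methoxyphenyl]propanenitrile oxide (formed in the flask) | COc1cc(CCC#[N+][O-])ccc1OCc1ccccc1 | intermediate
14 | (1S)-2-[4-(benzyloxy)phenyl]-1-[(5S)-3-{2-[4-(benzyloxy)-3-methoxyphenyl]ethyl}-4,5-dihydro-1,2-oxazol-5-yl]ethan-1-ol | COc1cc(CCC2=NO[C@@H](C2)[C@@H](O)Cc3ccc(OCc4ccccc4)cc3)ccc1OCc1ccccc1 | intermediate
15 | (2S,3S)-1-[4-(benzyloxy)phenyl]-7-[4-(benzyloxy)-3-methoxyphenyl]-5-iminoheptane-2,3-diol (formed in the flask) | COc1cc(CCC(=N)C[C@H](O)[C@@H](O)Cc2ccc(OCc3ccccc3)cc2)ccc1OCc1ccccc1 | intermediate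
16 | (5S,6S)-1-[4-(benzyloxy)-3-methoxyphenyl]-7-[4-(benzyloxy)phenyl]-5,6-dihydroxyheptan-3-one | COc1cc(CCC(=O)C[C@H](O)[C@@H](O)Cc2ccc(OCc3ccccc3)cc2)ccc1OCc1ccccc1 | intermediate
17 | 5,6-bis(O-diethylboryl) derivative of 16, the boron on the C5 oxygen of the heptanone (O3 of the target chain) bound to the ketone oxygen (formed in the flask) | COc1cc(CCC(=O)C[C@H](OB(CC)CC)[C@@H](OB(CC)CC)Cc2ccc(OCc3ccccc3)cc2)ccc1OCc1ccccc1 | intermediate
18 | (2S,3S,5S)-1-[4-(benzyloxy)phenyl]-7-[4-(benzyloxy)-3-methoxyphenyl]heptane-2,3,5-triol | COc1cc(CC[C@H](O)C[C@H](O)[C@@H](O)Cc2ccc(OCc3ccccc3)cc2)ccc1OCc1ccccc1 | intermediate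
19 | (2S,3S,5S)-1-(4-hydroxyphenyl)-7-(4-hydroxy-3-methoxyphenyl)heptane-2,3,5-triol | COc1cc(CC[C@H](O)C[C@H](O)[C@@H](O)Cc2ccc(O)cc2)ccc1O | target

Total step count: 9. Longest linear sequence: 7 steps (7 → 8 → 9 → 10 → 14 → 16 → 18 → 19; the branch from 1 is 6 steps).

Steps most likely to fail, riskiest first:

Step 6. Face selectivity may erode if donor solvent breaks the magnesium bridge, the nitrile oxide may dimerise to the furoxan before it reaches the alkene, or the hypochlorite may chlorinate the guaiacyl ring. The fallback sets out from 6 and comes back at 16, and would form C3–C4 instead by a chelation-controlled Mukaiyama aldol. Alcohol 6 would be protected as its 4-methoxybenzyl ether, 1-(benzyloxy)-4-{(2S)-2-[(4-methoxybenzyl)oxy]but-3-en-1-yl}benzene F1 (NaH, PMBCl, Bu4NI, DMF). The alkene would be cleaved (OsO4 cat., NaIO4, 2,6-lutidine, dioxane/H2O) to (S)-3-[4-(benzyloxy)phenyl]-2-[(4-methoxybenzyl)oxy]propanal F2. Commercial zingerone, 4-(4-hydroxy-3-methoxyphenyl)butan-2-one F3, would be benzylated (BnBr, K2CO3, acetone) to 4-[4-(benzyloxy)-3-methoxyphenyl]butan-2-one F4 and converted into its kinetic enol ether, {4-[4-(benzyloxy)-3-methoxyphenyl]but-1-en-2-yl}oxy(trimethyl)silane F5 (LDA, TMSCl, THF, −78 °C). MgBr2·OEt2 in CH2Cl2 at −78 °C would tie the aldehyde oxygen of F2 to its ether oxygen in a five-membered chelate, to which F5 should add on the face away from the CH2Ar group. This would give the 2,3-syn aldol (5S,6S)-1-[4-(benzyloxy)-3-methoxyphenyl]-7-[4-(benzyloxy)phenyl]-5-hydroxy-6-[(4-methoxybenzyl)oxy]heptan-3-one F6, and DDQ (CH2Cl2/pH 7 buffer) would then remove the 4-methoxybenzyl group to give 16.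

Step 8. The free C2 hydroxyl may compete with the ketone for the boron on O3, so that hydride delivery is no longer governed by the six-membered chelate and the 3,5-syn selectivity falls. The fallback sets out from 14 and comes back at 18, and would make the C3 hydroxyl the only free ligand. The C2 hydroxyl of 14 would be silylated (TBSOTf, 2,6-lutidine, CH2Cl2, −78 °C) to (5S)-5-{(1S)-2-[4-(benzyloxy)phenyl]-1-[(tert-butyldimethylsilyl)oxy]ethyl}-3-{2-[4-(benzyloxy)-3-methoxyphenyl]ethyl}-4,5-dihydro-1,2-oxazole F7. N–O cleavage as in step 7 would give (5S,6S)-1-[4-(benzyloxy)-3-methoxyphenyl]-7-[4-(benzyloxy)phenyl]-6-[(tert-butyldimethylsilyl)oxy]-5-hydroxyheptan-3-one F8. The Narasaka–Prasad reduction would then be run on this ordinary β-hydroxy ketone to give the C2-O-tert-butyldimethylsilyl ether of 18 F9, and TBAF in THF would return 18.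

Step 7. The benzyl ethers may be partly lost on the nickel surface and the N–O cleavage may stall, giving mixtures of partly deprotected material. The fallback sets out from 14 and comes back at 19, and would reverse the order of the end game so that debenzylation is intended. One hydrogenation of 14 over Pd(OH)2/C with B(OH)3 in MeOH/H2O would cleave the N–O bond and both O-benzyl bonds to give (5S,6S)-5,6-dihydroxy-1-(4-hydroxy-3-methoxyphenyl)-7-(4-hydroxyphenyl)heptan-3-one F10. The borinate-directed reduction (Et2BOMe 4.5 equiv, NaBH4, THF/MeOH, −78 °C) would then be run last on F10 to give 19 directly.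

Further compounds
F1 | step 6 | 1-(benzyloxy)-4-{(2S)-2-[(4-methoxybenzyl)oxy]but-3-en-1-yl}benzene | C=C[C@@H](OCc1ccc(OC)cc1)Cc1ccc(OCc2ccccc2)cc1
F2 | step 6 | (S)-3-[4-(benzyloxy)phenyl]-2-[(4-methoxybenzyl)oxy]propanal | O=C[C@@H](OCc1ccc(OC)cc1)Cc1ccc(OCc2ccccc2)cc1
F3 | step 6 | 4-(4-hydroxy-3-methoxyphenyl)butan-2-one (zingerone, bought) | COc1cc(CCC(C)=O)ccc1O
F4 | step 6 | 4-[4-(benzyloxy)-3-methoxyphenyl]butan-2-one | COc1cc(CCC(C)=O)ccc1OCc1ccccc1
F5 | step 6 | {4-[4-(benzyloxy)-3-methoxyphenyl]but-1-en-2-yl}oxy(trimethyl)silane | COc1cc(CCC(=C)O[Si](C)(C)C)ccc1OCc1ccccc1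
F6 | step 6 | (5S,6S)-1-[4-(benzyloxy)-3-methoxyphenyl]-7-[4-(benzyloxy)phenyl]-5-hydroxy-6-[(4-methoxybenzyl)oxy]heptan-3-one | COc1cc(CCC(=O)C[C@H](O)[C@@H](OCc2ccc(OC)cc2)Cc2ccc(OCc3ccccc3)cc2)ccc1OCc1ccccc1
F7 | step 8 | (5S)-5-{(1S)-2-[4-(benzyloxy)phenyl]-1-[(tert-butyldimethylsilyl)oxy]ethyl}-3-{2-[4-(benzyloxy)-3-methoxyphenyl]ethyl}-4,5-dihydro-1,2-oxazole | COc1cc(CCC2=NO[C@@H](C2)[C@@H](O[Si](C)(C)C(C)(C)C)Cc3ccc(OCc4ccccc4)cc3)ccc1OCc1ccccc1
F8 | step 8 | (5S,6S)-1-[4-(benzyloxy)-3-methoxyphenyl]-7-[4-(benzyloxy)phenyl]-6-[(tert-butyldimethylsilyl)oxy]-5-hydroxyheptan-3-one | COc1cc(CCC(=O)C[C@H](O)[C@@H](O[Si](C)(C)C(C)(C)C)Cc2ccc(OCc3ccccc3)cc2)ccc1OCc1ccccc1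
F9 | step 8 | C2-O-tert-butyldimethylsilyl ether of 18, (2S,3S,5S) | COc1cc(CC[C@H](O)C[C@H](O)[C@@H](O[Si](C)(C)C(C)(C)C)Cc2ccc(OCc3ccccc3)cc2)ccc1OCc1ccccc1
F10 | step 7 | (5S,6S)-5,6-dihydroxy-1-(4-hydroxy-3-methoxyphenyl)-7-(4-hydroxyphenyl)heptan-3-one | COc1cc(CCC(=O)C[C@H](O)[C@@H](O)Cc2ccc(O)cc2)ccc1O
A1 | direct plan | (S)-4-{2-[4-(tert-butyldimethylsilyloxy)-3-methoxyphenyl]ethyl}oxetan-2-one | O=C1C[C@H](CCc2ccc(O[Si](C)(C)C(C)(C)C)c(OC)c2)O1
A2 | direct plan | 2-[4-(tert-butyldimethylsilyloxy)phenyl]ethyl N,N-diisopropylcarbamate | CC(C)N(C(C)C)C(=O)OCCc1ccc(O[Si](C)(C)C(C)(C)C)cc1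
A3 | direct plan | (2S,5S)-1-[4-(tert-butyldimethylsilyloxy)phenyl]-7-[4-(tert-butyldimethylsilyloxy)-3-methoxyphenyl]-5-hydroxy-3-oxoheptan-2-yl N,N-diisopropylcarbamate | COc1cc(CC[C@H](O)CC(=O)[C@@H](OC(=O)N(C(C)C)C(C)C)Cc2ccc(O[Si](C)(C)C(C)(C)C)cc2)ccc1O[Si](C)(C)C(C)(C)C
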